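The readings are simulated from invented constants, noise included.

**The ratio.** One ratio carried my reckoning for the flask: how fast links form against how fast they are lost.

in all of them: first end groups 0.75 M
- ash: second end groups 1.4 equiv; run made earlier
- elm: second end groups 2.2 equiv; run made earlier
- flask: second end groups 1.00 equiv; time 30 h

| run | time / h | links / % | first end groups / % |
|---|---|---|---|
| ash | 0.250 | 91.8 | 2.6 |
| ash | 0.667 | 94.6 | 0 |
| ash | 2.00 | 90.0 | 0 |
| ash | 6.00 | 79.2 | 0 |
| ash | 20.0 | 63.7 | 0 |
| elm | 0.250 | 97.2 | 0.3 |
| elm | 0.667 | 96.0 | 0 |
| elm | 2.00 | 90.6 | 0 |
| elm | 6.00 | 80.5 | 0.4 |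
| elm | 20.0 | 65.5 | 0.1 |

(scatter of a reading: 0.3 percentage points)

- a reading or a percentage of links counts all its forms, free or not
- a reading of first end groups is of its free form alone

- when, up to 30 h, the flask holds most links
- the amount of links, in percent of the first end groups charged, at that time

**First instants.** In the ash run, free first end groups read 2.6% at 0.250 h. With that run's excess, this gave me a joining rate J of 24.6 h⁻¹ at the charged strength.

**The middle.** Ash links then fell from 94.6% at 0.667 h to 90.0% at 2.00 h. That is a loss rate λ of 0.0374 h⁻¹, far slower than J. I took joining as the fast step and carried both rates to the flask. Its charges are equal, so no excess sweeps up the tail. Fresh links arrive at J times the square of the free share, and the peak stands where that matches the loss. I reckoned it at 1.00 h.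

I called G = J/λ the race ratio; it was 658. At the peak, the unjoined share and the lost share are about equal, each one over the square root of G. The shortfall S is their sum, 7.80%, so I expected 92.2% links.

**The end.** Past its peak, the ash run kept falling, to 63.7% at 20.0 h.

**The forecast.** It said 90.5% at 1.1 h, holding that “excess second end groups hardly matter”. My peak came earlier and stood higher.

**The flask.** It gave 86.2% at 0.953 h.

    first end groups + second end groups → links (k = 40.0 M⁻¹ h⁻¹)
    first end groups + second end groups → rings, rate k2*[first end groups] as long as [second end groups] is above zero (k = 0.700 h⁻¹)
    links ⇌ isomer of the product (K = 0.630, k = 0.0430 h⁻¹)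
    first end groups + links ⇌ idle adduct, settled at all times (K = 1.30 M⁻¹)
    2 second end groups → self-condensation product (k = 0.00980 M⁻¹ h⁻¹)

**The gap.** The flask's shortfall was 13.8%, more than S, and rings stood at 6.30% at its best time. Joining outran ring closure 39 to one just after the start, but 23 to one at 0.0338 h; these are momentary ratios of rates, not a fixed factor.

**Lower charge.** For the neighbour at 0.19 M, same equivalents, G drops to 167, so S is 15.5% and the race gives 84.5%. That neighbour's computed best was 72.3%, with rings ending at 22.7%.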